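**Strategy.** Ring carbons: C1 (angelate), C2, C3 (methyl), C4 (acetate), C5, C6; side chain C1'(Me)–C2'–C3'(OAc)–C4'=C5'. The route exploits the two acetate oxygens on ring carbon C4 and side-chain carbon C3': a temporary Me2Si unit joins O–C3' to C4, so that a type 2 intramolecular Diels–Alder reaction of a (Z)-propenylsilane onto the 2-siloxydiene C2=C1(OSi)–C6=C5 forms C2–C3 and C5–C4, closes the cyclohexane ring, fixes C3 and C4 cis, and leaves a C–Si bond that Tamao oxidation turns into the C4 oxygen. Every stereocentre is relayed from (R)-citronellic acid (C1').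

Key step: step 7

Remark: compounds 1, 9 and 18 are taken as commercial. All selectivities below are expectations, not measured results.

**Step 1**
Reactants: 1 (3R)-3,7-dimethyloct-6-enoic acid ((R)-citronellic acid)
Product: 3 (3R,5E)-7-hydroxy-3,7-dimethyloct-5-enoic acid, via allylic hydroperoxide 2 (not isolated)
Conditions: O2, visible light, 5,10,15,20-tetraphenylporphyrin (cat.), CH2Cl2, 0 °C; then PPh3, 0 °C → rt
Reagents that add atoms: dioxygen, O=O
Why: Schenck ene reaction: singlet oxygen adds to the trisubstituted alkene with abstraction of a C5 hydrogen and shift of the double bond to C5=C6 (E), and PPh3 reduces the hydroperoxide; the isopropenyl regioisomer that should form alongside is carried on and removed in step 2, and C3 is untouched.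

**Step 2**
Reactants: 3 (3R,5E)-7-hydroxy-3,7-dimethyloct-5-enoic acid
Product: 4 (4R,6R)-4-methyl-6-(2-methylprop-1-en-1-yl)oxan-2-one (cis-lactone)
Conditions: (1S)-camphor-10-sulfonic acid (10 mol%), 4 Å molecular sieves, CH2Cl2, rt; aq NaHCO3 wash
Reagents that add atoms: none
Why: SN1' lactonisation of the rose oxide cyclisation type: the tertiary allylic alcohol ionises, the carboxyl oxygen captures the allyl cation at C5 in a six-membered ring, and reversible ionisation of the allylic lactone should let the product settle as the cis isomer with methyl and 2-methylpropenyl both equatorial, which sets C3' from C1'; the regioisomeric hydroxy acid stays acidic and is washed out.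

**Step 3**
Reactants: 4 (4R,6R)-4-methyl-6-(2-methylprop-1-en-1-yl)oxan-2-one
Product: 7 (4R,6R)-4-methyl-3-methylidene-6-(2-methylprop-1-en-1-yl)oxan-2-one, via Mannich base 5 (not isolated), via ammonium iodide 6 (not isolated)
Conditions: LiN(iPr)2, THF, −78 °C; CH2=NMe2+ I−, −78 °C → rt; MeI, MeOH, rt; aq NaHCO3, CH2Cl2, rt
Reagents that add atoms: Eschenmoser's salt (N,N-dimethylmethylideneammonium iodide), C=[N+](C)C.[I-]
Why: α-Methylenation of a lactone by enolate Mannich reaction with Eschenmoser's salt, N-methylation and Hofmann-type elimination under bicarbonate, conditions too mild to touch the existing stereocentres.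

**Step 4**
Reactants: 7 (4R,6R)-4-methyl-3-methylidene-6-(2-methylprop-1-en-1-yl)oxan-2-one
Product: 8 (4R,6R)-6-hydroxy-4,8-dimethyl-3-methylidenenon-7-en-2-one
Conditions: MeLi (1.05 equiv), THF, −78 °C; aq NH4Cl at −78 °C
Reagents that add atoms: methyllithium, [Li]C
Why: Mono-addition of MeLi to a lactone: hard 1,2-attack gives a lithium lactolate that is stable at −78 °C and opens on protonation to the δ-hydroxy methyl ketone, so a second addition and 1,4-addition should not occur.

**Step 5**
Reactants: 9 (1Z)-1-bromoprop-1-ene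
Product: 11 chloro(dimethyl)[(1Z)-prop-1-en-1-yl]silane, via (Z)-propenyllithium 10 (not isolated)
Conditions: Li (1% Na), Et2O, −10 °C; added to Me2SiCl2 (4 equiv), Et2O, −78 °C → rt; distillation
Reagents that add atoms: dichlorodimethylsilane, C[Si](C)(Cl)Cl
Why: Reductive lithiation of the vinyl bromide with retention of the Z geometry, then substitution at silicon by inverse addition to excess dichlorosilane so that only one chloride is replaced.

**Step 6**
Reactants: 8 (4R,6R)-6-hydroxy-4,8-dimethyl-3-methylidenenon-7-en-2-one; 11 chloro(dimethyl)[(1Z)-prop-1-en-1-yl]silane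
Product: 13 triethyl{[(4R,6R)-6-({dimethyl[(1Z)-prop-1-en-1-yl]silyl}oxy)-4,8-dimethyl-3-methylidenenona-1,7-dien-2-yl]oxy}silane, via silyl ether enone 12 (not isolated)
Conditions: 11, Et3N, 4-(dimethylamino)pyridine (cat.), CH2Cl2, 0 °C; then Et3SiOTf, Et3N, −78 → 0 °C
Reagents that add atoms: triethylsilyl trifluoromethanesulfonate, CC[Si](CC)(CC)OS(=O)(=O)C(F)(F)F
Why: O-Silylation of the secondary allylic alcohol, then soft enolisation (silyl triflate/amine) of the methyl ketone, whose methyl group is the only enolisable position, gives the cross-conjugated 2-silyloxy-1,3-diene; no stereocentre is touched.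

**Step 7**
Reactants: 13 triethyl{[(4R,6R)-6-({dimethyl[(1Z)-prop-1-en-1-yl]silyl}oxy)-4,8-dimethyl-3-methylidenenona-1,7-dien-2-yl]oxy}silane
Product: 14 (1R,4R,6R,10S)-2,2,6,10-tetramethyl-4-(2-methylprop-1-en-1-yl)-8-[(triethylsilyl)oxy]-3-oxa-2-silabicyclo[5.3.1]undec-7-ene
Conditions: PhMe (0.01 M), 2,6-di-tert-butyl-4-methylphenol (cat.), Et3N (trace), sealed tube, 190 °C
Reagents that add atoms: none
Why: Thermal, concerted, suprafacial [4+2] cycloaddition in which the electron-rich 2-siloxydiene C2=C1(OSiEt3)–C6=C5 adds to the tethered (Z)-propenylsilane, the nucleophilic terminus C2 bonding to the β-silyl carbon C3 and C5 to C4, so that tether and electronics ask for the same regiochemistry. The closest known reaction types are the temporary-silicon-tethered Diels–Alder reaction of vinylsilanes and the type 2 intramolecular Diels–Alder reaction that gives bridgehead alkenes. Two rings close: the cyclohexene by the cycloaddition itself, and the eight-membered oxasila ring C4–Si–O–C3'–C2'–C1'–C6–C5 through the new C4–C5 bond, in the 1,3-bridging mode of a five-atom tether on an inner diene carbon, which gives a bicyclo[5.3.1]undecene with a bridgehead enol ether. C3 and C4 become cis because the Z geometry is carried over, silicon being necessarily endo to reach C6. Their absolute configuration (3S,4R) is set by the tether stereocentres: C1' turns its hydrogen and not its methyl toward the C1 siloxy group, and C3' keeps the 2-methylpropenyl group outward (pseudo-equatorial) on the forming eight-membered ring, so the dienophile can reach one diene face only. The step needs facial selectivity and cyclisation faster than diene dimerisation; the matched syn pair C1'/C3' and high dilution are meant to secure them.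

**Step 8**
Reactants: 14 (1R,4R,6R,10S)-2,2,6,10-tetramethyl-4-(2-methylprop-1-en-1-yl)-8-[(triethylsilyl)oxy]-3-oxa-2-silabicyclo[5.3.1]undec-7-ene
Product: 15 (2S,4R,5S)-4-hydroxy-2-[(2R,4R)-4-hydroxy-6-methylhept-5-en-2-yl]-5-methylcyclohexan-1-one
Conditions: KF, KHCO3, 30% H2O2, THF/MeOH, 40 °C; aq Na2S2O3; then K2CO3 (cat.), MeOH, rt
Reagents that add atoms: hydrogen peroxide, OO
Why: Tamao–Fleming oxidation turns the C4–Si bond of the alkoxysilane into C4–OH with retention and frees the C3' hydroxyl, fluoride in methanol cleaves the bridgehead silyl enol ether to the ketone, and base-mediated epimerisation should place C6 in the configuration with side chain and C3 methyl both equatorial (an axial 4-oxygen costs little in a cyclohexanone, and the trans-fused hemiketal with the C3' hydroxyl favours the same epimer).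

**Step 9**
Reactants: 15 (2S,4R,5S)-4-hydroxy-2-[(2R,4R)-4-hydroxy-6-methylhept-5-en-2-yl]-5-methylcyclohexan-1-one
Product: 16 (1R,2S,5S)-5-[(2R,4R)-4-(acetyloxy)-6-methylhept-5-en-2-yl]-2-methyl-4-oxocyclohexyl acetate
Conditions: Ac2O, pyridine, 4-(dimethylamino)pyridine (cat.), CH2Cl2, 0 °C → rt
Reagents that add atoms: acetic anhydride, CC(=O)OC(C)=O
Why: Nucleophile-catalysed (Steglich-type) acetylation of both secondary alcohols; the ketone and all stereocentres are unaffected under these weakly basic conditions.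

**Step 10**
Reactants: 16 (1R,2S,5S)-5-[(2R,4R)-4-(acetyloxy)-6-methylhept-5-en-2-yl]-2-methyl-4-oxocyclohexyl acetate
Product: 17 (1R,2S,4R,5S)-5-[(2R,4R)-4-(acetyloxy)-6-methylhept-5-en-2-yl]-4-hydroxy-2-methylcyclohexyl acetate
Conditions: (3aS)-1-methyl-3,3-diphenyltetrahydro-1H,3H-pyrrolo[1,2-c][1,3,2]oxazaborole ((S)-Me-CBS, 0.2 equiv), catecholborane, PhMe, −78 °C
Reagents that add atoms: none
Why: CBS reduction: the (S)-oxazaborolidine distinguishes the branched C6 side from the C2 methylene and delivers hydride to the face that coincides with axial attack on the chair, which should give the equatorial (1R)-alcohol trans to the C6 side chain; acetates and alkene are inert to catecholborane at −78 °C.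

**Step 11**
Reactants: 17 (1R,2S,4R,5S)-5-[(2R,4R)-4-(acetyloxy)-6-methylhept-5-en-2-yl]-4-hydroxy-2-methylcyclohexyl acetate; 18 (2Z)-2-methylbut-2-enoic acid (angelic acid)
Product: 20 (1R,2S,4R,5S)-4-(acetyloxy)-2-[(2R,4R)-4-(acetyloxy)-6-methylhept-5-en-2-yl]-5-methylcyclohexyl (2Z)-2-methylbut-2-enoate (CNP0286954.1), via mixed anhydride 19 (not isolated)
Conditions: 18, 2,4,6-trichlorobenzoyl chloride, Et3N, PhMe, rt; then 17, PhMe, 80 °C (no nucleophilic catalyst)
Reagents that add atoms: none
Why: Yamaguchi-type acyl transfer from the mixed 2,4,6-trichlorobenzoic anhydride without nucleophilic catalyst, conditions that transfer the (Z)-2-methylbut-2-enoyl group to hindered secondary alcohols without Z to E isomerisation; C1 keeps its configuration because its C–O bond is not broken.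

**Compound list**

1 | (3R)-3,7-dimethyloct-6-enoic acid ((R)-citronellic acid) | OC(=O)C[C@H](C)CCC=C(C)C | starting material
2 | (3R,5E)-7-hydroperoxy-3,7-dimethyloct-5-enoic acid | OC(=O)C[C@H](C)C/C=C/C(C)(C)OO | intermediate
3 | (3R,5E)-7-hydroxy-3,7-dimethyloct-5-enoic acid | OC(=O)C[C@H](C)C/C=C/C(C)(C)O | intermediate
4 | (4R,6R)-4-methyl-6-(2-methylprop-1-en-1-yl)oxan-2-one | O=C1C[C@H](C)C[C@H](C=C(C)C)O1 | intermediate
5 | (4R,6R)-3-[(dimethylamino)methyl]-4-methyl-6-(2-methylprop-1-en-1-yl)oxan-2-one (C3 unassigned) | O=C1C(CN(C)C)[C@H](C)C[C@H](C=C(C)C)O1 | intermediate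
6 | trimethyl{[(4R,6R)-4-methyl-6-(2-methylprop-1-en-1-yl)-2-oxooxan-3-yl]methyl}ammonium iodide (C3 unassigned) | O=C1C(C[N+](C)(C)C)[C@H](C)C[C@H](C=C(C)C)O1.[I-] | intermediate
7 | (4R,6R)-4-methyl-3-methylidene-6-(2-methylprop-1-en-1-yl)oxan-2-one | O=C1C(=C)[C@H](C)C[C@H](C=C(C)C)O1 | intermediate
8 | (4R,6R)-6-hydroxy-4,8-dimethyl-3-methylidenenon-7-en-2-one | CC(=O)C(=C)[C@H](C)C[C@H](C=C(C)C)O | intermediate
9 | (1Z)-1-bromoprop-1-ene | C/C=C\Br | starting material
10 | (1Z)-prop-1-en-1-yllithium | C/C=C\[Li] | intermediate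
11 | chloro(dimethyl)[(1Z)-prop-1-en-1-yl]silane | C/C=C\[Si](C)(C)Cl | intermediate
12 | (4R,6R)-6-({dimethyl[(1Z)-prop-1-en-1-yl]silyl}oxy)-4,8-dimethyl-3-methylidenenon-7-en-2-one | CC(=O)C(=C)[C@H](C)C[C@H](C=C(C)C)O[Si](C)(C)/C=C\C | intermediate
13 | triethyl{[(4R,6R)-6-({dimethyl[(1Z)-prop-1-en-1-yl]silyl}oxy)-4,8-dimethyl-3-methylidenenona-1,7-dien-2-yl]oxy}silane | C=C(O[Si](CC)(CC)CC)C(=C)[C@H](C)C[C@H](C=C(C)C)O[Si](C)(C)/C=C\C | intermediate
14 | (1R,4R,6R,10S)-2,2,6,10-tetramethyl-4-(2-methylprop-1-en-1-yl)-8-[(triethylsilyl)oxy]-3-oxa-2-silabicyclo[5.3.1]undec-7-ene | CC[Si](CC)(CC)OC=1C[C@H](C)[C@H]([Si]2(C)C)CC=1[C@H](C)C[C@H](C=C(C)C)O2 | intermediate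
15 | (2S,4R,5S)-4-hydroxy-2-[(2R,4R)-4-hydroxy-6-methylhept-5-en-2-yl]-5-methylcyclohexan-1-one | O=C1C[C@H](C)[C@H](O)C[C@H]1[C@H](C)C[C@H](C=C(C)C)O | intermediate
16 | (1R,2S,5S)-5-[(2R,4R)-4-(acetyloxy)-6-methylhept-5-en-2-yl]-2-methyl-4-oxocyclohexyl acetate | O=C1C[C@H](C)[C@H](OC(C)=O)C[C@H]1[C@H](C)C[C@H](C=C(C)C)OC(C)=O | intermediate
17 | (1R,2S,4R,5S)-5-[(2R,4R)-4-(acetyloxy)-6-methylhept-5-en-2-yl]-4-hydroxy-2-methylcyclohexyl acetate | O[C@@H]1C[C@H](C)[C@H](OC(C)=O)C[C@H]1[C@H](C)C[C@H](C=C(C)C)OC(C)=O | intermediate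
18 | (2Z)-2-methylbut-2-enoic acid (angelic acid) | C/C=C(/C)C(=O)O | starting material
19 | (2Z)-2-methylbut-2-enoic 2,4,6-trichlorobenzoic anhydride | C/C=C(/C)C(=O)OC(=O)c1c(Cl)cc(Cl)cc1Cl | intermediate
20 | (1R,2S,4R,5S)-4-(acetyloxy)-2-[(2R,4R)-4-(acetyloxy)-6-methylhept-5-en-2-yl]-5-methylcyclohexyl (2Z)-2-methylbut-2-enoate | C/C=C(/C)C(=O)O[C@@H]1C[C@H](C)[C@H](OC(C)=O)C[C@H]1[C@H](C)C[C@H](C=C(C)C)OC(C)=O | target

**Step count.** Total: 11 steps. Longest linear sequence: 10 steps (steps 1–4 and 6–11); step 5 is a one-step side branch.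

**Steps most likely to fail**

1. Step 7. The unactivated (Z)-propenylsilane may cycloadd more slowly than the triene dimerises or decomposes at the temperature needed, or the tether may not discriminate the diene faces well enough. The fallback gives up the tether and uses an alkenyl(dialkyl)borane, a far more reactive dienophile, in an intermolecular Diels–Alder reaction. It sets out from 8: acetylation (Ac2O, pyridine, 4-(dimethylamino)pyridine) gives (4R,6R)-4,8-dimethyl-3-methylidene-2-oxonon-7-en-6-yl acetate F1, and Et3SiOTf/Et3N converts it into the siloxydiene acetate F2. (Z)-Propenyllithium 10 with 9-methoxy-9-borabicyclo[3.3.1]nonane and then BF3·OEt2 gives 9-[(1Z)-prop-1-en-1-yl]-9-borabicyclo[3.3.1]nonane F3. F2 and F3 in PhMe at 25–60 °C should give the cyclohexenylborane F4 with boron para to the siloxy group and boron cis to the methyl. NaBO3·4H2O in THF/H2O oxidises the C–B bond with retention, dilute AcOH work-up cleaves the enol ether, and a trace of DBU in CH2Cl2 equilibrates C6, to give the keto alcohol F5. Acetylation under the conditions of step 9 comes back to the route at 16. Without the tether the diene face is no longer controlled by the substrate, so the (3S,4R) product would have to be separated from its ring diastereomer.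

2. Step 2. The allyl cation may eliminate to dienes faster than it is captured, or the cis preference of the ring closure may be incomplete. The fallback replaces substrate control by reagent control at C3'. It sets out from 3: Me3SiCHN2 in MeOH/PhMe gives the methyl ester F6. Pyridinium chlorochromate, [C5H5NH][CrO3Cl], in CH2Cl2 effects the oxidative 1,3-transposition of the tertiary allylic alcohol (Babler–Dauben oxidation) to methyl (3R)-3,7-dimethyl-5-oxooct-6-enoate F7. CBS reduction with (S)-Me-CBS and catecholborane in PhMe at −78 °C should give the (5R)-allylic alcohol F8. Pyridinium p-toluenesulfonate in PhMe at 60 °C closes the δ-hydroxy ester to the lactone and comes back to the route at 4.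

3. Step 8. The epimerisation at C6 may not be one-sided enough, because the wanted chair carries an axial C4–OH and the C6 epimer can escape into a chair with axial C3 methyl. The fallback relays C6 from C1' through a temporary ring instead. It sets out from 15 as its C6 epimer mixture: HC(OMe)3 and pyridinium p-toluenesulfonate in MeOH at 40 °C convert the δ-hydroxy ketone into the bicyclic methyl ketal F9. Under the acid the ketal equilibrates through its enol ether, and the trans-fused isomer in which the C6–C5 bond, the C1' methyl and the C3' alkenyl group are all equatorial on the oxane chair should be strongly preferred. Mild hydrolysis (pyridinium p-toluenesulfonate, acetone/H2O, rt) comes back to the route at 15 as a single C6 epimer, which is acetylated at once.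

**Further compounds**

F1 | step 7 | (4R,6R)-4,8-dimethyl-3-methylidene-2-oxonon-7-en-6-yl acetate | CC(=O)C(=C)[C@H](C)C[C@H](C=C(C)C)OC(C)=O
F2 | step 7 | (4R,6R)-4,8-dimethyl-3-methylidene-2-[(triethylsilyl)oxy]nona-1,7-dien-6-yl acetate | C=C(O[Si](CC)(CC)CC)C(=C)[C@H](C)C[C@H](C=C(C)C)OC(C)=O
F3 | step 7 | 9-[(1Z)-prop-1-en-1-yl]-9-borabicyclo[3.3.1]nonane | C/C=C\B1C2CCCC1CCC2
F4 | step 7 | (4R,6R)-6-{(4S,5R)-5-(9-borabicyclo[3.3.1]nonan-9-yl)-4-methyl-2-[(triethylsilyl)oxy]cyclohex-1-en-1-yl}-2-methylhept-2-en-4-yl acetate | CC[Si](CC)(CC)OC=1C[C@H](C)[C@H](B2C3CCCC2CCC3)CC=1[C@H](C)C[C@H](C=C(C)C)OC(C)=O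
F5 | step 7 | (4R,6R)-6-[(1S,4S,5R)-5-hydroxy-4-methyl-2-oxocyclohexyl]-2-methylhept-2-en-4-yl acetate | O=C1C[C@H](C)[C@H](O)C[C@H]1[C@H](C)C[C@H](C=C(C)C)OC(C)=O
F6 | step 2 | methyl (3R,5E)-7-hydroxy-3,7-dimethyloct-5-enoate | COC(=O)C[C@H](C)C/C=C/C(C)(C)O
F7 | step 2 | methyl (3R)-3,7-dimethyl-5-oxooct-6-enoate | COC(=O)C[C@H](C)CC(=O)C=C(C)C
F8 | step 2 | methyl (3R,5R)-5-hydroxy-3,7-dimethyloct-6-enoate | COC(=O)C[C@H](C)C[C@H](C=C(C)C)O
F9 | step 8 | (2R,4R,4aS,6R,7S,8aR)-8a-methoxy-4,7-dimethyl-2-(2-methylprop-1-en-1-yl)octahydro-2H-chromen-6-ol (trans-fused) | CO[C@@]12C[C@H](C)[C@H](O)C[C@H]1[C@H](C)C[C@H](C=C(C)C)O2
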